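The runs were generated by integration from invented constants; the scatter is artificial.

**The pitfall.** A reagent charge looks like the handle on the yield from a suspended solid, and I want to test that before trusting it on the south-west flask, using the south run beside it.

| flask | solid substrate | reagent | remark | time |
|---|---|---|---|---|
| south-west | 2 mM | 2.4 mM (fed, over 2.0 min) | the very flask that is asked about, followed so far |  |
| south | 2 mM | 3.6 mM (fed, over 2.0 min) | run made earlier |  |
| flask | 2.0 mM | 2.40 mM (fed, over 2.0 min) |  | 40 min |

| run | time / min | solid substrate / % | target / % |
|---|---|---|---|
| south-west | 0.167 | 99.9 | 1.0 |
| south-west | 0.500 | 99.4 | 0.3 |
| south-west | 0.833 | 98.1 | 0 |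
| south-west | 1.33 | 97.0 | 2.0 |
| south-west | 2.00 | 96.7 | 2.6 |
| south-west | 2.50 | 94.9 | 3.9 |
| south-west | 3.00 | 94.4 | 4.6 |
| south | 0.833 | 97.6 | 0.5 |
| south | 2.50 | 94.5 | 3.9 |
| south | 5.00 | 93.4 | 5.0 |
| south | 6.00 | 91.5 | 5.5 |
| south | 10.0 | 91.5 | 5.1 |
| south | 12.0 | 91.0 | 5.5 |
| south | 15.0 | 91.7 | 5.4 |

(each reading ± 0.5 percentage points)

- which holds at 40 min: what has brought the reaction to rest, or that it has not come to rest (for what has run out or reacted, a solid counts together with what of it has only dissolved) (it is still moving / all of the solid substrate has reacted / the reagent has run out first)
- part of the solid substrate that has turned into other species by 40 min (what has only dissolved does not count)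
- how much target there is at 40 min, in percent of the solid substrate charged

- amounts and yields of target count solid product too
- given per volume of solution although it is solid: solid substrate, solid product
- the numbers in the tables scatter by 0.5 percentage points (one standard deviation)
- steps under discussion: solid substrate <-> dissolved substrate; dissolved substrate + reagent -> target; solid product <-> target; 2 reagent -> homo dimer
- at the start none of the solid substrate is in solution
- what has only dissolved of solid substrate counts as not reacted
- the reaction counts as stopped when no species that holds the solid substrate changes by six tenths of a point or more over the second half of the time

**Plateau fraction.** The target readings of the south run lie level within their scatter from 6.00 min on, so I replace its late curve by its mean. This plateau fraction, the mean share of the charged solid substrate read as target on that level, is 5.38%, and as a reading it carries an error of about 0.25 percentage points.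

**Bench rule.** The habit at the bench is to scale target with reagent. The charges stand at 0.667 to one, so the south-west flask should end near 3.58%.

**Its border.** That flask already reads 4.6% at 3.00 min, which is more than the rule allows. At 2.50 min it matches the south run, 3.9% against 3.9%, although the south run received more reagent. So at this ratio of charges the readings do not bear out the proportion: they stand 1 point above it, with a scatter of 0.5 points.

**My reckoning.** I therefore keep the plateau fraction for this flask, whose solid charge equals that of the south run, and I count converted solid as target. The last reading of the south run still shows 91.7% of solid substrate on a level curve, so I expect the reagent to be the limiting reagent in the south-west flask too, despite 1.20 equivalents. I also assume that, with the reagent charge and feed of this flask held and solid left, the plateau fraction times the solid charge stays constant.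

The forecast says the reagent has run out first, with 5% converted and 5% target, since “dimerisation outruns the slow route through the sparingly dissolved substrate”.

The south-west flask gives: the reagent has run out first, with 5.45% converted and 5.45% target.

    solid substrate ⇌ dissolved substrate, rate k1*(cs1 - [dissolved substrate]) while solid is left; crystals form when [dissolved substrate] > cs1 (solubility = 0.0470 mM, k = 0.0180 s⁻¹)
    dissolved substrate + reagent → target (k = 130 L mol⁻¹ s⁻¹)
    solid product ⇌ target, rate k3*(cs3 - [target]) while solid is left; crystals form when [target] > cs3 (solubility = 0.770 mM, k = 0.460 s⁻¹)
    2 reagent → homo dimer (k = 94.0 L mol⁻¹ s⁻¹)

**What stands.** At 1.25 min in the south-west flask, the homo dimer step uses reagent at 33 times the rate of the target step. At 40.0 min in that flask, with 0% of the reagent left, the homo dimer holds 95.5% of the reagent charge and the target 4.54%, and the 5.45% of target stands beside my plateau fraction of 5.38%. For a neighbour flask with 0.80 mM of solid substrate and the same reagent charge, the plateau fraction times the solid charge gives 13.4%, and that neighbour flask holds 13.6% target.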